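**Retrosynthetic overview**

1. Locants: C1 = quaternary oxirane carbon (bears C7H2OBz), C2 and C3 = acetoxy carbons, C4 and C5 = carbinols, C6 = oxirane CH. The route rests on two features of the cyclohexane ring. The all-trans oxygen triad on C3, C4 and C5 is O4, O3 and O2 of D-glucose in the correct absolute sense. The ring bond C1–C6 ties sugar C6 to the anomeric carbon.
2. Late stage: the C4/C5 diol is unmasked from benzyl ethers and the C2 acetate comes from a C2 alcohol. The oxirane (second and last ring formed) comes from C2–OH-directed epoxidation of the C1=C6 alkene.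
3. The C2 alcohol comes from 1,2-reduction of a C2 enone. C1–C7 is cut back to formaldehyde (Morita–Baylis–Hillman), the benzoate to benzoyl chloride, and the enone to a β-hydroxy ketone.
4. Key disconnection C1–C6: the β-hydroxy cyclohexanone is the first ring formed, at the expense of the pyranose ring. It arises by Ferrier carbocyclization of a 4-O-acetyl-2,3-di-O-benzyl hex-5-enopyranoside.
5. That enol ether is reached from methyl α-D-glucopyranoside in six protecting-group and functional-group steps. The sugar 4-O-acetate is carried through as the C3 acetate of the target.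

Key step: step 7

Assumption: the carbocyclization product is drawn as the C6 epimer expected to prevail; both epimers converge on the same enone in the following step, so the route does not depend on this centre.

**Step 1**
Reactants: 1 methyl α-D-glucopyranoside
Product: 2 methyl 4,6-O-[(R)-benzylidene]-α-D-glucopyranoside
Conditions: PhCH(OMe)2, CSA (cat.), DMF, 60 °C, reduced pressure
Reagents that add atoms: benzaldehyde dimethyl acetal, COC(OC)c1ccccc1
Why: Acid-catalysed transacetalization under thermodynamic control closes the trans-decalin-like 1,3-dioxane on O4/O6, and the new acetal carbon takes the (R) configuration that puts phenyl equatorial.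

**Step 2**
Reactants: 2 methyl 4,6-O-[(R)-benzylidene]-α-D-glucopyranoside
Product: 3 methyl 2,3-di-O-benzyl-4,6-O-[(R)-benzylidene]-α-D-glucopyranoside
Conditions: NaH, BnBr, Bu4NI (cat.), DMF, 0 °C → rt
Reagents that add atoms: benzyl bromide, BrCc1ccccc1
Why: Williamson etherification of the two remaining hydroxyls, under basic conditions to which the acetal and the glycoside are inert and which touch no stereocentre.

**Step 3**
Reactants: 3 methyl 2,3-di-O-benzyl-4,6-O-[(R)-benzylidene]-α-D-glucopyranoside
Product: 4 methyl 2,3-di-O-benzyl-α-D-glucopyranoside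
Conditions: 80% aq. AcOH, 70 °C
Reagents that add atoms: none
Why: Mild acid hydrolysis cleaves the benzylidene acetal, which is far more labile than the methyl glycoside or the benzyl ethers, and frees O4 and O6.

**Step 4**
Reactants: 4 methyl 2,3-di-O-benzyl-α-D-glucopyranoside
Product: 5 methyl 2,3-di-O-benzyl-6-deoxy-6-iodo-α-D-glucopyranoside
Conditions: I2, PPh3, imidazole, toluene, 70 °C
Reagents that add atoms: iodine, [I][I]
Why: Garegg–Samuelsson (Appel-type) iodination runs by SN2 displacement of an alkoxyphosphonium ion, which is fast only at the primary C6, so the secondary 4-OH should stay free.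

**Step 5**
Reactants: 5 methyl 2,3-di-O-benzyl-6-deoxy-6-iodo-α-D-glucopyranoside
Product: 6 methyl 4-O-acetyl-2,3-di-O-benzyl-6-deoxy-6-iodo-α-D-glucopyranoside
Conditions: Ac2O, pyridine, DMAP (cat.), 0 °C → rt
Reagents that add atoms: acetic anhydride, CC(=O)OC(C)=O
Why: DMAP-catalysed acylation of the only free hydroxyl places on sugar O4 the acetate that becomes the C3 acetate of the target.

**Step 6**
Reactants: 6 methyl 4-O-acetyl-2,3-di-O-benzyl-6-deoxy-6-iodo-α-D-glucopyranoside
Product: 7 methyl 4-O-acetyl-2,3-di-O-benzyl-6-deoxy-α-D-xylo-hex-5-enopyranoside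
Conditions: DBU, THF, reflux
Reagents that add atoms: none
Why: E2 dehydroiodination with the non-nucleophilic amidine base removes H5 and iodide to give the exocyclic enol ether, a procedure known to spare O-acyl groups on 6-iodo glycosides.

**Step 7**
Reactants: 7 methyl 4-O-acetyl-2,3-di-O-benzyl-6-deoxy-α-D-xylo-hex-5-enopyranoside
Product: 10 (2S,3R,4S,5S)-2-acetoxy-3,4-bis(benzyloxy)-5-hydroxycyclohexanone, via mercurio hemiketal 8 (not isolated), via mercurio keto aldehyde 9 (not isolated)
Conditions: Hg(OCOCF3)2 (5 mol %), acetone–H2O (2:1), rt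
Reagents that add atoms: water, O
Why: Divalent mercury and water add across the electron-rich C5=C6 enol ether of the sugar (Hg on the terminal carbon) to give hemiketal 8, which opens and loses methanol to the α-mercurio keto aldehyde 9; its mercury enolate attacks the aldehyde carbon (target C6) through target C1, and CF3CO2H frees the aldolate and returns Hg(OCOCF3)2, so the metal turns over. The reaction type is the Ferrier carbocyclization of 6-deoxyhex-5-enopyranosides, established for ether- and ester-protected gluco substrates alike. The cyclohexane closes in a 6-(enolendo)-exo-trig aldol, a favoured mode, because both enolate carbons (target C1 and C2) end up inside the new ring while the aldehyde C=O stays outside it. The only new stereocentre, C6, is governed by a chair-like transition state that keeps the three sugar-derived substituents equatorial and holds the aldehyde oxygen axial within reach of the enolate-bound mercury, so the hydroxyl should come out axial and cis to the C5 benzyloxy group, and it is deleted again in step 8. The step needs chemoselectivity for the enol ether and integrity of C3–C5, and both are secured because the enol ether is the only π-nucleophile present and the almost neutral aqueous medium at room temperature should neither cleave the acetate or benzyl ethers nor enolize C3 nor start β-elimination.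

**Step 8**
Reactants: 10 (2S,3R,4S,5S)-2-acetoxy-3,4-bis(benzyloxy)-5-hydroxycyclohexanone
Product: 12 (4S,5R,6S)-6-acetoxy-4,5-bis(benzyloxy)cyclohex-2-enone, via C6 mesylate 11 (not isolated)
Conditions: MsCl, Et3N, CH2Cl2, 0 °C → rt
Reagents that add atoms: methanesulfonyl chloride, CS(=O)(=O)Cl (its atoms sit only in 11 and leave again; none remains in 12)
Why: Mesylation of the C6 carbinol followed by E1cB elimination through the C1 enolate gives the conjugated enone, the mesylate being a far better leaving group than the C4 benzyloxy group that a C3 enolate would have to expel.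

**Step 9**
Reactants: 12 (4S,5R,6S)-6-acetoxy-4,5-bis(benzyloxy)cyclohex-2-enone; 13 formaldehyde
Product: 14 (4S,5R,6S)-6-acetoxy-4,5-bis(benzyloxy)-2-(hydroxymethyl)cyclohex-2-enone
Conditions: 37% aq. HCHO, DMAP (0.3 equiv), THF, rt
Reagents that add atoms: formaldehyde, C=O
Why: In this Morita–Baylis–Hillman reaction DMAP adds reversibly to C6, the C1 enolate captures formaldehyde to form C1–C7 and loss of DMAP restores the enone, a hydroxymethylation documented for cyclohex-2-enones including polyoxygenated ones and run here with a weak base at room temperature so that the C3 acetate and the C3 configuration should hold.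

**Step 10**
Reactants: 14 (4S,5R,6S)-6-acetoxy-4,5-bis(benzyloxy)-2-(hydroxymethyl)cyclohex-2-enone; 15 benzoyl chloride
Product: 16 [(3S,4R,5S)-5-acetoxy-3,4-bis(benzyloxy)-6-oxocyclohex-1-en-1-yl]methyl benzoate
Conditions: BzCl, pyridine, CH2Cl2, 0 °C
Reagents that add atoms: benzoyl chloride, O=C(Cl)c1ccccc1
Why: O-Acylation of the only hydroxyl with an acid chloride in pyridine, kept cold and free of DMAP so that the allylic benzoate formed is not displaced in an SN2′ sense.

**Step 11**
Reactants: 16 [(3S,4R,5S)-5-acetoxy-3,4-bis(benzyloxy)-6-oxocyclohex-1-en-1-yl]methyl benzoate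
Product: 17 [(3S,4R,5R,6S)-5-acetoxy-3,4-bis(benzyloxy)-6-hydroxycyclohex-1-en-1-yl]methyl benzoate
Conditions: NaBH4, CeCl3·7H2O, MeOH, −78 °C
Reagents that add atoms: none
Why: In the Luche reduction the hard cerium-modified methoxyborohydride attacks the carbonyl 1,2 and axially on the half-chair that keeps the C3–C5 substituents equatorial, so the new C2 hydroxyl should be pseudo-equatorial and trans to the C3 acetate, as is the rule for glucose-derived 4,5,6-trioxygenated cyclohexenones.

**Step 12**
Reactants: 17 [(3S,4R,5R,6S)-5-acetoxy-3,4-bis(benzyloxy)-6-hydroxycyclohex-1-en-1-yl]methyl benzoate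
Product: 18 [(1R,2R,3R,4R,5R,6S)-3-acetoxy-4,5-bis(benzyloxy)-2-hydroxy-7-oxabicyclo[4.1.0]heptan-1-yl]methyl benzoate
Conditions: mCPBA, Na2HPO4, CH2Cl2, 0 °C → rt
Reagents that add atoms: mCPBA (3-chloroperoxybenzoic acid), O=C(OO)c1cccc(Cl)c1
Why: In this Henbest epoxidation, hydrogen bonding of the peracid to the pseudo-equatorial C2 hydroxyl delivers oxygen to the face cis to it, which is also the face opposite the C5 benzyloxy group, so directing and steric effects together set C1 and C6.

**Step 13**
Reactants: 18 [(1R,2R,3R,4R,5R,6S)-3-acetoxy-4,5-bis(benzyloxy)-2-hydroxy-7-oxabicyclo[4.1.0]heptan-1-yl]methyl benzoate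
Product: 19 [(1S,2R,3S,4R,5R,6S)-2,3-diacetoxy-4,5-bis(benzyloxy)-7-oxabicyclo[4.1.0]heptan-1-yl]methyl benzoate
Conditions: Ac2O, pyridine, DMAP (cat.), CH2Cl2, 0 °C → rt
Reagents that add atoms: acetic anhydride, CC(=O)OC(C)=O
Why: DMAP-catalysed acetylation of the hindered C2 hydroxyl proceeds at oxygen with retention at C2, and the oxirane and the esters are inert to it.

**Step 14**
Reactants: 19 [(1S,2R,3S,4R,5R,6S)-2,3-diacetoxy-4,5-bis(benzyloxy)-7-oxabicyclo[4.1.0]heptan-1-yl]methyl benzoate
Product: 20 [(1S,2R,3S,4R,5R,6S)-2,3-diacetoxy-4,5-dihydroxy-7-oxabicyclo[4.1.0]heptan-1-yl]methyl benzoate (CNP0171674.1)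
Conditions: H2 (1 atm), Pd(OH)2/C, EtOAc, rt
Reagents that add atoms: none
Why: Catalytic hydrogenolysis cleaves only the benzylic C–O bonds of the two ethers, while the oxirane (neither benzylic nor allylic), the benzoate and the acetates should persist in a neutral aprotic solvent, as is known for benzyl-protected cyclitol epoxides.

**Compound list**

1 | methyl α-D-glucopyranoside | CO[C@@H]1[C@H](O)[C@@H](O)[C@H](O)[C@@H](CO)O1 | starting material
2 | methyl 4,6-O-[(R)-benzylidene]-α-D-glucopyranoside | CO[C@@H]1[C@H](O)[C@@H](O)[C@@H]2O[C@H](c3ccccc3)OC[C@H]2O1 | intermediate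
3 | methyl 2,3-di-O-benzyl-4,6-O-[(R)-benzylidene]-α-D-glucopyranoside | CO[C@@H]1[C@H](OCc3ccccc3)[C@@H](OCc3ccccc3)[C@@H]2O[C@H](c3ccccc3)OC[C@H]2O1 | intermediate
4 | methyl 2,3-di-O-benzyl-α-D-glucopyranoside | CO[C@@H]1[C@H](OCc2ccccc2)[C@@H](OCc2ccccc2)[C@H](O)[C@@H](CO)O1 | intermediate
5 | methyl 2,3-di-O-benzyl-6-deoxy-6-iodo-α-D-glucopyranoside | CO[C@@H]1[C@H](OCc2ccccc2)[C@@H](OCc2ccccc2)[C@H](O)[C@@H](CI)O1 | intermediate
6 | methyl 4-O-acetyl-2,3-di-O-benzyl-6-deoxy-6-iodo-α-D-glucopyranoside | CO[C@@H]1[C@H](OCc2ccccc2)[C@@H](OCc2ccccc2)[C@H](OC(C)=O)[C@@H](CI)O1 | intermediate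
7 | methyl 4-O-acetyl-2,3-di-O-benzyl-6-deoxy-α-D-xylo-hex-5-enopyranoside | CO[C@@H]1[C@H](OCc2ccccc2)[C@@H](OCc2ccccc2)[C@H](OC(C)=O)C(=C)O1 | intermediate
8 | mercurio hemiketal: the 5-hydroxy-6-(trifluoroacetoxymercurio) adduct of 7, C5 configuration not defined, not isolated | CO[C@@H]1[C@H](OCc2ccccc2)[C@@H](OCc2ccccc2)[C@H](OC(C)=O)C(O)(C[Hg]OC(=O)C(F)(F)F)O1 | intermediate
9 | mercurio keto aldehyde: 4-O-acetyl-2,3-di-O-benzyl-6-deoxy-6-(trifluoroacetoxymercurio)-aldehydo-D-xylo-hexos-5-ulose, not isolated | O=C[C@H](OCc1ccccc1)[C@@H](OCc1ccccc1)[C@H](OC(C)=O)C(=O)C[Hg]OC(=O)C(F)(F)F | intermediate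
10 | (2S,3R,4S,5S)-2-acetoxy-3,4-bis(benzyloxy)-5-hydroxycyclohexanone (ketone = C2, carbinol = C6) | CC(=O)O[C@H]1[C@H](OCc2ccccc2)[C@@H](OCc2ccccc2)[C@@H](O)CC1=O | intermediate
11 | C6 mesylate: the 5-O-methanesulfonate of 10, not isolated | CC(=O)O[C@H]1[C@H](OCc2ccccc2)[C@@H](OCc2ccccc2)[C@@H](OS(C)(=O)=O)CC1=O | intermediate
12 | (4S,5R,6S)-6-acetoxy-4,5-bis(benzyloxy)cyclohex-2-enone | CC(=O)O[C@H]1[C@H](OCc2ccccc2)[C@@H](OCc2ccccc2)C=CC1=O | intermediate
13 | formaldehyde | C=O | starting material
14 | (4S,5R,6S)-6-acetoxy-4,5-bis(benzyloxy)-2-(hydroxymethyl)cyclohex-2-enone | CC(=O)O[C@H]1[C@H](OCc2ccccc2)[C@@H](OCc2ccccc2)C=C(CO)C1=O | intermediate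
15 | benzoyl chloride | O=C(Cl)c1ccccc1 | starting material
16 | [(3S,4R,5S)-5-acetoxy-3,4-bis(benzyloxy)-6-oxocyclohex-1-en-1-yl]methyl benzoate | CC(=O)O[C@H]1[C@H](OCc2ccccc2)[C@@H](OCc2ccccc2)C=C(COC(=O)c2ccccc2)C1=O | intermediate
17 | [(3S,4R,5R,6S)-5-acetoxy-3,4-bis(benzyloxy)-6-hydroxycyclohex-1-en-1-yl]methyl benzoate | CC(=O)O[C@H]1[C@H](OCc2ccccc2)[C@@H](OCc2ccccc2)C=C(COC(=O)c2ccccc2)[C@@H]1O | intermediate
18 | [(1R,2R,3R,4R,5R,6S)-3-acetoxy-4,5-bis(benzyloxy)-2-hydroxy-7-oxabicyclo[4.1.0]heptan-1-yl]methyl benzoate | CC(=O)O[C@H]1[C@H](OCc2ccccc2)[C@@H](OCc2ccccc2)[C@@H]2O[C@]2(COC(=O)c2ccccc2)[C@@H]1O | intermediate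
19 | [(1S,2R,3S,4R,5R,6S)-2,3-diacetoxy-4,5-bis(benzyloxy)-7-oxabicyclo[4.1.0]heptan-1-yl]methyl benzoate | CC(=O)O[C@H]1[C@H](OCc2ccccc2)[C@@H](OCc2ccccc2)[C@@H]2O[C@]2(COC(=O)c2ccccc2)[C@@H]1OC(C)=O | intermediate
20 | [(1S,2R,3S,4R,5R,6S)-2,3-diacetoxy-4,5-dihydroxy-7-oxabicyclo[4.1.0]heptan-1-yl]methyl benzoate (CNP0171674.1) | CC(=O)O[C@H]1[C@H](O)[C@@H](O)[C@@H]2O[C@]2(COC(=O)c2ccccc2)[C@@H]1OC(C)=O | target

**Total step count:** 14. **Longest linear sequence:** 14 steps (fully linear from 1).

**Steps most likely to fail**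

**Step 9 (Morita–Baylis–Hillman hydroxymethylation).** The α′-acetoxy enone is base-sensitive. Acetate cleavage, epimerization at C3, or β-elimination of the C4 benzyloxy group followed by aromatization may outrun the slow C–C bond formation.

The fallback sets out from 12 and comes back at 14. It forms C1–C7 by cross-coupling instead of enolate chemistry. α-Iodination of 12 (I2, pyridine–CH2Cl2, rt) should give (4S,5R,6S)-6-acetoxy-4,5-bis(benzyloxy)-2-iodocyclohex-2-enone F1. Stille coupling of F1 with (tributylstannyl)methanol (Pd(PPh3)4, zerovalent palladium, dioxane, 80 °C) should then deliver 14 under essentially neutral, water-free conditions.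

**Step 11 (Luche reduction).** Three things may go wrong:
- Hydride may add in a conjugate or SN2′ manner with expulsion of the allylic benzoate.
- Facial selectivity at C2 may be incomplete.
- The new C2 alkoxide may pull over a neighbouring acyl group.

The fallback sets out from 14 and comes back at 17. It reduces before any leaving group sits on C7. NaBH4/CeCl3·7H2O in MeOH at −78 °C on 14 should give (1R,2S,5S,6R)-5,6-bis(benzyloxy)-2-hydroxy-3-(hydroxymethyl)cyclohex-3-en-1-yl acetate F2. Its primary C7 hydroxyl is then benzoylated selectively with one equivalent of 15 (pyridine–CH2Cl2, −30 °C) to give 17.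

**Step 12 (directed epoxidation).** Three allylic C–O bonds, one of them an ester, deactivate the alkene. Oxidation may therefore be sluggish, and forcing conditions would erode facial selectivity and invite acyl migration.

The fallback sets out from 14 and comes back at 18. It epoxidizes before benzoylation, by metal-bound instead of hydrogen-bond-guided delivery. The diol F2, made from 14 as described above, carries two allylic hydroxyls on C2 and C7. With VO(acac)2 (cat.) and t-BuOOH (CH2Cl2, 0 °C → rt) these can bind vanadium on the C2–O face. The product should be (1R,2R,3R,4R,5R,6S)-4,5-bis(benzyloxy)-2-hydroxy-1-(hydroxymethyl)-7-oxabicyclo[4.1.0]heptan-3-yl acetate F3. Selective benzoylation of its primary hydroxyl with 15 (pyridine–CH2Cl2, −30 °C) gives 18.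

**Further compounds**

F1 | step 9 | (4S,5R,6S)-6-acetoxy-4,5-bis(benzyloxy)-2-iodocyclohex-2-enone | CC(=O)O[C@H]1[C@H](OCc2ccccc2)[C@@H](OCc2ccccc2)C=C(I)C1=O
F2 | step 11 | (1R,2S,5S,6R)-5,6-bis(benzyloxy)-2-hydroxy-3-(hydroxymethyl)cyclohex-3-en-1-yl acetate | CC(=O)O[C@H]1[C@H](OCc2ccccc2)[C@@H](OCc2ccccc2)C=C(CO)[C@@H]1O
F3 | step 12 | (1R,2R,3R,4R,5R,6S)-4,5-bis(benzyloxy)-2-hydroxy-1-(hydroxymethyl)-7-oxabicyclo[4.1.0]heptan-3-yl acetate | CC(=O)O[C@H]1[C@H](OCc2ccccc2)[C@@H](OCc2ccccc2)[C@@H]2O[C@]2(CO)[C@@H]1O
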